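## Structural features

The target is a cembrane-type diterpenoid in which a 14-membered carbocycle (C4, C5, C6, C7 to C17) is bridged between C4 and C6 by a six-membered lactone (C2, C3, ring oxygen, C4, C5, C6), so that C4–C5–C6 is common to both rings. Its seven stereocentres are 2S,4R,6R,9S,10S,13S,17S: C2 and C6 are vicinal in the lactone, C4 is 1,3 to C6 and bonded directly to the tertiary carbinol C17, C9/C10 form a trans trisubstituted epoxide, and C13 is an isolated tertiary centre that carries the hydroperoxide next to the E C14=C15 alkene. In the lactone the C2 methyl is trans to the C6 ring bond and the C4 and C6 ring bonds are cis, so all three substituents can be equatorial and the enolisable C2 can be corrected by equilibration. The tertiary allylic hydroperoxide is fragile toward reductants, acid and base, the epoxide toward acid and transannular attack by the C17 hydroxyl, and the lactone toward nucleophiles and strong base. The hydroperoxide must therefore come last and the epoxide late. The real difficulty is to close the 14-membered ring and to fix the remote centres C6, C9/C10 and C13 relative to C4/C17 without a rigid element between them. The key step exploits the fact that C6 is the β-carbon and C2 the α-carbon of the C3 acyl group: on an open-chain E C2=C6 thioenoate the C7–C11 arm can be attached at C6 and the methyl group at C2 in one operation.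

## Logic of the disconnections

36 to 35. The C13–O bond is cut and the alkene is returned from C14=C15 to C13=C14 (retro-ene). This removes the most fragile group and one stereocentre, and leaves every earlier step free of peroxide constraints. The forward step needs oxygen to bond to C13 and not to C14, to take hydrogen from C15 and not from the C13 methyl, and to approach the correct face. 35 contains no other alkene.

35 to 34 to 32. The C12–S bond is added back, then the ring bond C11–C12 is cut. This is the only ring bond flanked by the two oxygenated CH2 termini that the key step delivers. C12 is allylic and can carry a sulfone-stabilised anion, and C11 next to the finished epoxide becomes the electrophile. The macrocycle opens to a chain. The forward step needs high dilution, a single deprotonation at the sulfone CH2 in the presence of the lactone C2–H, a silylated C17 oxygen so that the base stoichiometry is defined, and a desulfonylation that leaves C13=C14 in place.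

32 to 31 to 30. The C11–I bond goes back to C11–OH, and the C9–O and C10–O bonds of the epoxide are cut to the E C9=C10 alkene. An allylic alcohol allows a reagent-controlled epoxidation that does not depend on the remote centres. The demand is that C13=C14 is not an allylic alcohol at that stage (it is an allylic sulfone) and that the C11 oxygen is unveiled alone.

30 to 29 to 28 to 26. Protecting-group and functional-group changes only: the PMB ether at C11, the silyl ether at C17, and the C12–S bond back to C12–OH. The order is forced, because the sulfinate displacement at C12 must precede any halide at C11. This requires C12–OH free while C11–O is still masked, hence the acid-labile silyl ether at C12 and the oxidatively cleaved PMB ether at C11 in 24.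

26 to 24. The lactone C3–O bond is cut to an open-chain thioester with the C4 and C17 oxygens tied as an acetonide. This makes C2 a centre that is corrected thermodynamically after ring closure. The forward step needs the secondary C4–OH to win over the tertiary C17–OH, and one acid treatment to remove the acetonide and the C12 silyl ether without touching the PMB ether.

24 to 12, 21 and 22 (key disconnection). The C6–C7 and C2–CH3 bonds are cut. Both carbons belong to the C3 acyl unit, so an E thioenoate accepts a carbon nucleophile at C6 and an electrophile at C2. Three components result, and the C7–C11 arm arrives with its E alkene and oxygen in place. The forward step needs catalyst control at C6, a Grignard reagent that carries only an ether and an alkene, and an enolate that can be alkylated. The protecting groups of 12 are kept as the acid-labile pair (acetonide, silyl ether), with the PMB ether on 21, for the reason given in the previous paragraph.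

12 to 9 and 11, and 11 to 10. The C2=C6 double bond is cut (cross-metathesis), then the acyl C–S bond of 11. This removes the thioenoate from the chiral fragment and leaves a terminal alkene. The forward step needs E selectivity and an inert trisubstituted alkene.

9 to 8 to 7. The C12–O bond is cut back to the E methyl of an isopropylidene terminus. The oxygen is thereby introduced late by a site-selective allylic oxidation.

7 to 6 to 5 to 4. The C5–C6 bond is cut (vinyl nucleophile on the C5 sulfonate), then the acetonide and the sulfonate ester are taken off. C5 is thereby the former C1 of 1, so no carbon is lost and C4 needs no separate asymmetric reaction. A route through a C4 aldehyde would need an inverting opening of a tertiary epoxide carbon and an additional reagent-controlled allylation. The forward steps need selective activation of the primary hydroxyl, masking of the C4 and C17 hydroxyls before the organometallic step so that the Grignard reagent meets no acidic proton and no alkoxide can close onto C5, and a displacement at a primary carbon that carries a β-oxygen.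

4 to 2 to 1. The C4–O and C17–O bonds are traced to one epoxide. C17 keeps its oxygen. C4 is inverted by the intramolecular displacement of the Payne rearrangement. One asymmetric epoxidation therefore sets both centres.

21 to 20 to 19 to 18 to 17 to 14 to 13. The C–Mg bond comes from C–Br and C–OH. The C9–CH3 and C10–C11 bonds are cut (carboalumination, then formaldehyde) to a terminal alkyne. The syn carbometalation fixes the E geometry of C9=C10.

## Other disconnections considered

Alternative 1: The cut is C5–C6. In the forward direction Bu3SnH and AIBN would turn the primary iodide of the 16-membered macrolactone A2 into a C5 radical. This radical adds across the ring to C6 of the E C2=C6 enoate in a six-membered endo mode and closes the lactone and the 14-membered carbocycle together, giving A1 after hydrogen transfer to C2. In its favour: the large ring is first closed as an ester, which is easier than a carbon–carbon macrocyclisation. The polarity is matched (nucleophilic alkyl radical, electron-poor β-carbon). The C2 methyl blocks the competing five-membered closure. A1 is the same compound as 35, reached without installing and removing a sulfone. On ring-forming economy and on avoiding the allylic desulfonylation this plan is the better one. Against it: C6 would be set only by the conformation of the macrolactone. The ester must adopt a reactive conformation. Simple reduction of the iodide competes. The C5 radical is β to an acyloxy group. The iodomethyl group has to be built next to the tertiary carbinol with the epoxide already present. C2 arises by hydrogen transfer and is corrected by equilibration, as in the chosen plan, so the two are equal on that point. The chosen plan sets C6 by a chiral catalyst on an open chain, which is the more predictable control element.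

Alternative 2: The cuts are the four C–O bonds of the C4–C17 and C9–C10 epoxides. In the forward direction Ti(OiPr)4, L-(+)-diethyl tartrate and t-BuOOH would epoxidise both allylic alcohols of the diol A4 in one flask to give A3. The C2/C6 part would be cut out of the ring of (R)-limonene A5. In its favour: two reagent-controlled epoxidations in one operation, with the statistical gain in enantiopurity of a double asymmetric reaction. C6 comes from the chiral pool with no catalyst uncertainty, which is better than the chosen plan on that point. The C4–C17 epoxide can later be opened at C4 by the C3 carboxyl with inversion, giving the lactone and the C17 hydroxyl together. Against it: A3 ends in two chemically equivalent epoxy alcohol termini (C11 and C16) that must be told apart. The four-carbon unit C12–C15 must still be joined by two more carbon–carbon bonds, one of them the macrocyclisation. C2 would come from an unselective hydroboration, although it is epimerisable as in the chosen plan. Both plans use the same Sharpless step for C9/C10 and are equal there. The chosen plan is more convergent after its key step, with one ring bond left to form.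

Alternative 3: The cuts are C4–C5 and the ring O–C3 bond. In the forward direction a titanium–BINOL Lewis acid made from Ti(OiPr)4 would join the aldehyde A7 with the silyloxy diene A8 in a hetero-Diels–Alder reaction to give the dihydropyranone A6. In its favour: the whole lactone ring and C4 are made in one catalytic step. The union is convergent. The later centres C6 and C2 would be set on a six-membered ring, where 1,3-induction from C4 and thermodynamic control at C2 are reliable. On the definition of C2/C6 this is equal to or better than an open-chain alkylation. Against it: A7 is an α-quaternary, α-acyloxy aldehyde, hindered and able to chelate, and the catalyst must override it. C17 has to be made beforehand by an inverting opening at a tertiary epoxide carbon. The methoxy group at C6 must afterwards be exchanged for the C7 arm (hydrolysis, enol triflate, sp2–sp3 coupling, conjugate reduction), which costs about four steps for a bond the chosen key step makes directly. The chosen plan is shorter and takes C4 and C17 from one epoxide. Alternative 3 has the more rigid stereocontrol at C6.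

Key step: step 16

Remarks before the steps. Atom numbers C2–C17 are those of the first section. The structures of 12, 21 and 24 agree with the target configuration (2S,4R,6R,17S, E alkenes). Assumption: the copper complex of (R,S)-Josiphos is taken to deliver the alkyl group to the Re face of C6 of a linear S-ethyl E-thioenoate (giving 6R). If the opposite sense applies to 12, the (S,R)-ligand is used and nothing else changes.

Step 1
Reactants: 1 geraniol
Product: 2 (2S,3S)-2,3-epoxygeraniol
Conditions: Ti(OiPr)4 (5 mol%), L-(+)-diethyl tartrate (7 mol%), t-BuOOH, 4 Å MS, CH2Cl2, −20 °C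
Reagents that add atoms: tert-butyl hydroperoxide, CC(C)(C)OO
Why: Sharpless asymmetric epoxidation of an E allylic alcohol; L-(+)-tartrate gives the 2S,3S epoxide, which fixes the future C17 (S) and a C4 centre that is inverted in step 2; the remote trisubstituted alkene has no directing hydroxyl and is untouched.

Step 2
Reactants: 2 (2S,3S)-2,3-epoxygeraniol
Product: 4 (2R,3S)-3,7-dimethyloct-6-ene-1,2,3-triol, via terminal epoxide 3 (not isolated)
Conditions: NaOH (0.5 M), H2O/t-BuOH, 75 °C
Reagents that add atoms: water, O
Why: Payne rearrangement followed by hydroxide opening; the primary alkoxide displaces the epoxide oxygen at the future C4 with inversion (giving 4R) while the C17–O bond is never broken (17S kept), and hydroxide then attacks the unhindered CH2 of 3.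

Step 3
Reactants: 4 (2R,3S)-3,7-dimethyloct-6-ene-1,2,3-triol
Product: 5 (2R,3S)-2,3-dihydroxy-3,7-dimethyloct-6-enyl 4-methylbenzenesulfonate
Conditions: TsCl (1.05 equiv), Bu2SnO (2 mol%), Et3N, CH2Cl2, 0 °C
Reagents that add atoms: 4-toluenesulfonyl chloride, Cc1ccc(cc1)S(Cl)(=O)=O
Why: Tin-acetal-catalysed selective sulfonylation of the primary hydroxyl of a 1,2-diol; the secondary and tertiary hydroxyls do not react under these conditions and no stereocentre is touched.

Step 4
Reactants: 5 (2R,3S)-2,3-dihydroxy-3,7-dimethyloct-6-enyl 4-methylbenzenesulfonate
Product: 6 [(4R,5S)-2,2,5-trimethyl-5-(4-methylpent-3-enyl)-1,3-dioxolan-4-yl]methyl 4-methylbenzenesulfonate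
Conditions: 2,2-dimethoxypropane, PPTS (cat.), CH2Cl2, rt
Reagents that add atoms: 2,2-dimethoxypropane, COC(C)(C)OC
Why: Acid-catalysed transketalisation of the secondary/tertiary 1,2-diol to its acetonide; the tosylate is inert to PPTS, and the one group that masks the C4 and C17 oxygens is removed by the acid treatment of step 17.

Step 5
Reactants: 6 [(4R,5S)-2,2,5-trimethyl-5-(4-methylpent-3-enyl)-1,3-dioxolan-4-yl]methyl 4-methylbenzenesulfonate
Product: 7 (4S,5R)-2,2,4-trimethyl-4-(4-methylpent-3-enyl)-5-(prop-2-enyl)-1,3-dioxolane
Conditions: CH2=CHMgBr (3 equiv), CuI (20 mol%), THF, −30 °C to rt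
Reagents that add atoms: vinylmagnesium bromide, C=C[Mg]Br
Why: Copper-catalysed cross-coupling of a primary alkyl tosylate with a vinyl Grignard reagent (SN2 displacement by the vinylcuprate formed in the flask) forms C5–C6; with both hydroxyls held in the acetonide no alkoxide is present, so the reagent is consumed only by the coupling, and C4 and C17 are not touched.

Step 6
Reactants: 7 (4S,5R)-2,2,4-trimethyl-4-(4-methylpent-3-enyl)-5-(prop-2-enyl)-1,3-dioxolane
Product: 8 E allylic alcohol (C12 hydroxyl) of acetonide 7
Conditions: SeO2 (0.3 equiv), t-BuOOH, salicylic acid (cat.), CH2Cl2, rt; then NaBH4, MeOH, 0 °C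
Reagents that add atoms: tert-butyl hydroperoxide, CC(C)(C)OO
Why: Selenium dioxide allylic oxidation (ene reaction then 2,3-sigmatropic shift) attacks the E methyl of the trisubstituted alkene and gives the E allylic alcohol; the monosubstituted vinyl group reacts far more slowly, and the borohydride treatment returns any over-oxidised enal to 8.

Step 7
Reactants: 8 E allylic alcohol (C12 hydroxyl) of acetonide 7
Product: 9 tert-butyldimethylsilyl ether of 8
Conditions: TBSCl, imidazole, CH2Cl2, rt
Reagents that add atoms: tert-butyldimethylsilyl chloride, CC(C)(C)[Si](C)(C)Cl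
Why: Standard silylation of a primary alcohol; the silyl ether removes the acidic proton before the Grignard step and is later cleaved together with the acetonide.

Step 8
Reactants: 10 acryloyl chloride
Product: 11 S-ethyl prop-2-enethioate
Conditions: EtSH, NaOH, H2O/cyclohexane, BHT (cat.), 0 °C
Reagents that add atoms: ethanethiol, CCS
Why: Two-phase Schotten–Baumann acylation of the thiolate; substitution at the acid chloride is faster than conjugate addition at 0 °C and the radical inhibitor suppresses polymerisation.

Step 9
Reactants: 9 tert-butyldimethylsilyl ether of 8; 11 S-ethyl prop-2-enethioate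
Product: 12 E thioenoate with C4,C17 acetonide and C12 silyl ether
Conditions: second-generation Hoveyda–Grubbs catalyst RuCl2(=CH-C6H4-2-OiPr)(H2IMes) (5 mol%), 11 (3 equiv), CH2Cl2, 40 °C
Reagents that add atoms: none
Why: Olefin cross-metathesis of a terminal alkene with an electron-poor acryloyl partner; the E isomer is the thermodynamic product and the trisubstituted C13=C14 alkene does not take part.

Step 10
Reactants: 13 but-3-yn-1-ol
Product: 14 (but-3-ynyloxy)(tert-butyl)dimethylsilane
Conditions: TBSCl, imidazole, CH2Cl2, rt
Reagents that add atoms: tert-butyldimethylsilyl chloride, CC(C)(C)[Si](C)(C)Cl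
Why: Standard silylation; it distinguishes the future C7 oxygen from the allylic C11 oxygen introduced next.

Step 11
Reactants: 14 (but-3-ynyloxy)(tert-butyl)dimethylsilane
Product: 17 (2E)-5-(tert-butyldimethylsilyloxy)-3-methylpent-2-en-1-ol, via alkenylalane 15 (not isolated), via lithium alanate 16 (not isolated)
Conditions: Me3Al (2 equiv), Cp2ZrCl2 (0.25 equiv), CH2Cl2, 0 °C to rt; then n-BuLi, THF, −78 °C; (CH2O)n, −78 °C to rt
Reagents that add atoms: trimethylaluminium, C[Al](C)C; formaldehyde (as paraformaldehyde), C=O
Why: Zirconium-catalysed carboalumination adds CH3 and Al syn across the terminal alkyne with Al on the terminal carbon, which fixes the E geometry of C9=C10; the derived alanate attacks formaldehyde with retention to form C10–C11.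

Step 12
Reactants: 17 (2E)-5-(tert-butyldimethylsilyloxy)-3-methylpent-2-en-1-ol
Product: 18 4-methoxybenzyl ether of 17
Conditions: NaH, 4-MeOC6H4CH2Cl, Bu4NI (cat.), THF/DMF, 0 °C to rt
Reagents that add atoms: 4-methoxybenzyl chloride, COc1ccc(CCl)cc1
Why: Williamson etherification; the PMB ether is inert to Grignard reagents and to the later acid step and is removed oxidatively.

Step 13
Reactants: 18 4-methoxybenzyl ether of 17
Product: 19 (3E)-5-(4-methoxybenzyloxy)-3-methylpent-3-en-1-ol
Conditions: Bu4NF, THF, rt
Reagents that add atoms: none
Why: Fluoride cleavage of the silyl ether; the PMB ether and the alkene are unaffected.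

Step 14
Reactants: 19 (3E)-5-(4-methoxybenzyloxy)-3-methylpent-3-en-1-ol
Product: 20 1-[(2E)-5-bromo-3-methylpent-2-enyloxymethyl]-4-methoxybenzene
Conditions: CBr4, PPh3, CH2Cl2, 0 °C
Reagents that add atoms: carbon tetrabromide, BrC(Br)(Br)Br
Why: Appel bromination of a primary homoallylic alcohol under neutral conditions; no allylic transposition is possible at this position.

Step 15
Reactants: 20 1-[(2E)-5-bromo-3-methylpent-2-enyloxymethyl]-4-methoxybenzene
Product: 21 (3E)-5-(4-methoxybenzyloxy)-3-methylpent-3-enylmagnesium bromide
Conditions: Mg turnings (I2-activated), Et2O, 35 °C; titrated solution kept at or below rt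
Reagents that add atoms: magnesium, [Mg]
Why: Grignard formation from a primary alkyl bromide; ether solvent is chosen because the copper step loses selectivity in THF, and the reagent is kept cool so that the homoallylic carbanion does not displace the allylic ether.

Step 16
Reactants: 12 E thioenoate with C4,C17 acetonide and C12 silyl ether; 21 (3E)-5-(4-methoxybenzyloxy)-3-methylpent-3-enylmagnesium bromide; 22 iodomethane
Product: 24 C2-methyl C6-alkyl thioester (2S,6R; C4,C17 acetonide; C11 PMB ether; C12 silyl ether), via magnesium enolate 23 (not isolated)
Conditions: CuBr·SMe2 (5 mol%), (R,S)-Josiphos [(R)-1-[(S)-2-(diphenylphosphino)ferrocenyl]ethyldicyclohexylphosphine] (6 mol%), t-BuOMe, −75 °C, 21 (1.3 equiv) added over 2 h; then 22 (5 equiv), DMPU, −75 to −30 °C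
Reagents that add atoms: none
Why: Three-component conjugate addition with enolate alkylation. Transmetalation of 21 to the chiral copper bromide–diphosphine complex gives an alkylcopper–magnesium species that binds the s-cis thioenoate as a π-complex, adds oxidatively at C6 to a trivalent copper intermediate and eliminates reductively, forming C6–C7 and leaving the magnesium enolate 23, which is then C-methylated by 22 in an SN2 step assisted by DMPU to form C2–CH3. The closest known reaction types are the copper–Josiphos addition of Grignard reagents to S-alkyl E-thioenoates and its tandem forms in which the magnesium enolate is trapped by an aldehyde or by an internal alkyl halide; trapping by iodomethane is a short extension of these. No ring is closed. C6 is set by the ligand (delivery to the Re face of C6 gives 6R), since the nearest resident centre C4 is two atoms away and biases the face only weakly. C2 is set in the alkylation, and because the two branches on C6 are of similar size a mixture of 2S and 2R is expected, which is acceptable because C2 is equilibrated in step 17. The step needs 1,4- over 1,2-addition (secured by the thioester, the low temperature and the slow addition), inert acetonide, silyl and PMB ethers (the C4 oxygen is δ to the carbonyl and cannot be eliminated), and C-methylation of an enolate that must not collapse to a ketene (kept at or below −30 °C).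

Step 17
Reactants: 24 C2-methyl C6-alkyl thioester (2S,6R; C4,C17 acetonide; C11 PMB ether; C12 silyl ether)
Product: 26 lactone diol (2S,4R,6R,17S; C12 and C17 hydroxyls; C11 PMB ether), via trihydroxy thioester 25 (not isolated)
Conditions: TsOH·H2O (0.2 equiv), MeOH, 40 °C; Et3N, evaporate; DBU (2 equiv), PhMe (0.01 M), 70 °C
Reagents that add atoms: none
Why: Acid-catalysed transketalisation and desilylation free the C4, C17 and C12 hydroxyls while the PMB ether stays; DBU-promoted acyl transfer from sulfur to the secondary C4 hydroxyl closes the six-membered lactone (the tertiary C17 hydroxyl would need a seven-membered ring) and equilibrates the enolisable C2 toward the all-equatorial 2S isomer, any remaining 2R lactone being separated and resubmitted.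

Step 18
Reactants: 26 lactone diol (2S,4R,6R,17S; C12 and C17 hydroxyls; C11 PMB ether)
Product: 28 C12 phenyl sulfone of lactone 26, via allylic mesylate 27 (not isolated)
Conditions: MsCl, Et3N, CH2Cl2, −40 °C; then PhSO2Na, Bu4NI (cat.), DMF, 0 °C to rt
Reagents that add atoms: sodium benzenesulfinate, [Na+].[O-]S(=O)c1ccccc1
Why: Selective mesylation of the primary allylic hydroxyl (the tertiary one does not react at −40 °C) and SN2 displacement by sulfinate at sulfur give the allylic sulfone at the primary carbon without allylic shift.

Step 19
Reactants: 28 C12 phenyl sulfone of lactone 26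
Product: 29 C17 triethylsilyl ether of sulfone 28
Conditions: Et3SiOTf, 2,6-lutidine, CH2Cl2, −78 °C
Reagents that add atoms: triethylsilyl trifluoromethanesulfonate, CC[Si](CC)(CC)OS(=O)(=O)C(F)(F)F
Why: Silyl triflate silylation of the tertiary alcohol; with no free hydroxyl left next to the lactone, the base in step 23 is consumed only by the sulfone and no alkoxide can attack the lactone.

Step 20
Reactants: 29 C17 triethylsilyl ether of sulfone 28
Product: 30 C11 allylic alcohol (PMB removed)
Conditions: DDQ, CH2Cl2/pH 7 buffer, 0 °C
Reagents that add atoms: none
Why: Oxidative cleavage of the PMB ether by DDQ (hydride abstraction, then hydrolysis of the hemiacetal); silyl ether, sulfone, lactone and alkenes are inert at 0 °C.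

Step 21
Reactants: 30 C11 allylic alcohol (PMB removed)
Product: 31 (9S,10S)-epoxy alcohol
Conditions: Ti(OiPr)4 (1.1 equiv), L-(+)-diethyl tartrate (1.3 equiv), t-BuOOH, 4 Å MS, CH2Cl2, −20 °C
Reagents that add atoms: tert-butyl hydroperoxide, CC(C)(C)OO
Why: Sharpless asymmetric epoxidation of the E allylic alcohol; L-(+)-tartrate sets 9S,10S by reagent control in the same sense as in step 1, and C13=C14 has no allylic hydroxyl and is deactivated by the sulfone.

Step 22
Reactants: 31 (9S,10S)-epoxy alcohol
Product: 32 C11 epoxy iodide
Conditions: I2, PPh3, imidazole, THF, 0 °C, dark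
Reagents that add atoms: iodine, II
Why: Appel-type iodination of a primary 2,3-epoxy alcohol by SN2 at the CH2 carbon; the epoxide and its configuration are untouched.

Step 23
Reactants: 32 C11 epoxy iodide
Product: 34 macrocyclic sulfone (14-membered ring; C12 sulfone as either epimer; C17 hydroxyl), via macrocyclic silyl ether 33 (not isolated)
Conditions: LiN(SiMe3)2 (1.0 equiv, syringe pump), THF (2 mM), −78 to −20 °C; AcOH; then HF·pyridine, pyridine, THF, 0 °C
Reagents that add atoms: none
Why: Intramolecular alkylation of a sulfone-stabilised allylic carbanion at its α-carbon by a primary iodide (14-membered exo closure) under high dilution forms C11–C12; one equivalent of base selects the more acidic sulfone CH2 over the lactone C2–H and leaves no base to deprotonate the product; buffered fluoride then removes the silyl group; the new C12 centre is removed in step 24.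

Step 24
Reactants: 34 macrocyclic sulfone (14-membered ring; C12 sulfone as either epimer; C17 hydroxyl)
Product: 35 14-membered epoxy alkenyl hydroxy lactone (2S,4R,6R,9S,10S,17S; E C13=C14)
Conditions: Na(Hg) (5%), Na2HPO4, MeOH/THF, −20 °C
Reagents that add atoms: none
Why: Reductive desulfonylation by electron transfer from sodium amalgam; the allyl anion is protonated by methanol, the phosphate buffer protects the lactone, and epoxide and hydroxyl are inert; protonation at C12 gives the required C13=C14 alkene.

Step 25
Reactants: 35 14-membered epoxy alkenyl hydroxy lactone (2S,4R,6R,9S,10S,17S; E C13=C14)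
Product: 36 target hydroperoxide CNP0297487.4 (2S,4R,6R,9S,10S,13S,17S)
Conditions: O2, tetraphenylporphyrin (cat.), visible light, CH2Cl2, −20 °C; no reductive work-up
Reagents that add atoms: dioxygen, O=O
Why: Schenck ene reaction of singlet oxygen with the only alkene; oxygen bonds to C13 and takes a hydrogen from C15 on the more crowded side of the alkene, moving the double bond to C14=C15 (E); the C13 configuration is set by attack on the outer face of the ring conformer and is expected, not assured, to be 13S.

## Compound list

1 | geraniol, (2E)-3,7-dimethylocta-2,6-dien-1-ol | CC(C)=CCC/C(C)=C/CO | starting material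
2 | [(2S,3S)-3-methyl-3-(4-methylpent-3-enyl)oxiran-2-yl]methanol | OC[C@@H]1O[C@@]1(C)CCC=C(C)C | intermediate
3 | (2S)-6-methyl-2-[(2R)-oxiran-2-yl]hept-5-en-2-ol (terminal epoxide, not isolated) | C[C@](O)(CCC=C(C)C)[C@H]1CO1 | intermediate
4 | (2R,3S)-3,7-dimethyloct-6-ene-1,2,3-triol | C[C@](O)(CCC=C(C)C)[C@H](O)CO | intermediate
5 | (2R,3S)-2,3-dihydroxy-3,7-dimethyloct-6-enyl 4-methylbenzenesulfonate | C[C@](O)(CCC=C(C)C)[C@H](O)COS(=O)(=O)c1ccc(C)cc1 | intermediate
6 | [(4R,5S)-2,2,5-trimethyl-5-(4-methylpent-3-enyl)-1,3-dioxolan-4-yl]methyl 4-methylbenzenesulfonate | Cc1ccc(cc1)S(=O)(=O)OC[C@H]1OC(C)(C)O[C@@]1(C)CCC=C(C)C | intermediate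
7 | (4S,5R)-2,2,4-trimethyl-4-(4-methylpent-3-enyl)-5-(prop-2-enyl)-1,3-dioxolane | C=CC[C@H]1OC(C)(C)O[C@@]1(C)CCC=C(C)C | intermediate
8 | (2E)-2-methyl-5-[(4S,5R)-2,2,4-trimethyl-5-(prop-2-enyl)-1,3-dioxolan-4-yl]pent-2-en-1-ol | C=CC[C@H]1OC(C)(C)O[C@@]1(C)CC/C=C(\C)CO | intermediate
9 | tert-butyldimethylsilyl ether of 8 | C=CC[C@H]1OC(C)(C)O[C@@]1(C)CC/C=C(\C)CO[Si](C)(C)C(C)(C)C | intermediate
10 | acryloyl chloride | C=CC(Cl)=O | starting material
11 | S-ethyl prop-2-enethioate | C=CC(=O)SCC | intermediate
12 | S-ethyl (2E)-4-[(4R,5S)-5-[(3E)-5-(tert-butyldimethylsilyloxy)-4-methylpent-3-enyl]-2,2,5-trimethyl-1,3-dioxolan-4-yl]but-2-enethioate | CCSC(=O)/C=C/C[C@H]1OC(C)(C)O[C@@]1(C)CC/C=C(\C)CO[Si](C)(C)C(C)(C)C | intermediate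
13 | but-3-yn-1-ol | C#CCCO | starting material
14 | (but-3-ynyloxy)(tert-butyl)dimethylsilane | C#CCCO[Si](C)(C)C(C)(C)C | intermediate
15 | [(1E)-4-(tert-butyldimethylsilyloxy)-2-methylbut-1-enyl]dimethylalane (not isolated) | C[Al](C)/C=C(\C)CCO[Si](C)(C)C(C)(C)C | intermediate
16 | lithium butyl[(1E)-4-(tert-butyldimethylsilyloxy)-2-methylbut-1-enyl]dimethylaluminate (not isolated) | [Li+].CCCC[Al-](C)(C)/C=C(\C)CCO[Si](C)(C)C(C)(C)C | intermediate
17 | (2E)-5-(tert-butyldimethylsilyloxy)-3-methylpent-2-en-1-ol | OC/C=C(\C)CCO[Si](C)(C)C(C)(C)C | intermediate
18 | tert-butyl{[(3E)-5-(4-methoxybenzyloxy)-3-methylpent-3-enyl]oxy}dimethylsilane | COc1ccc(COC/C=C(\C)CCO[Si](C)(C)C(C)(C)C)cc1 | intermediate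
19 | (3E)-5-(4-methoxybenzyloxy)-3-methylpent-3-en-1-ol | COc1ccc(COC/C=C(\C)CCO)cc1 | intermediate
20 | 1-[(2E)-5-bromo-3-methylpent-2-enyloxymethyl]-4-methoxybenzene | COc1ccc(COC/C=C(\C)CCBr)cc1 | intermediate
21 | (3E)-5-(4-methoxybenzyloxy)-3-methylpent-3-enylmagnesium bromide | Br[Mg]CC/C(C)=C/COCc1ccc(OC)cc1 | intermediate
22 | iodomethane | CI | starting material
23 | bromomagnesium enolate of the C6-alkylated thioester (6R; enolate geometry not assigned; not isolated) | CCSC(O[Mg]Br)=C[C@H](CC/C(C)=C/COCc1ccc(OC)cc1)C[C@H]1OC(C)(C)O[C@@]1(C)CC/C=C(\C)CO[Si](C)(C)C(C)(C)C | intermediate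
24 | S-ethyl (2S,3R,6E)-3-{[(4R,5S)-5-[(3E)-5-(tert-butyldimethylsilyloxy)-4-methylpent-3-enyl]-2,2,5-trimethyl-1,3-dioxolan-4-yl]methyl}-8-(4-methoxybenzyloxy)-2,6-dimethyloct-6-enethioate (route numbering 2S,6R; expected together with its 2R epimer) | CCSC(=O)[C@@H](C)[C@H](CC/C(C)=C/COCc1ccc(OC)cc1)C[C@H]1OC(C)(C)O[C@@]1(C)CC/C=C(\C)CO[Si](C)(C)C(C)(C)C | intermediate
25 | S-ethyl (2S,3R,6E)-8-(4-methoxybenzyloxy)-2,6-dimethyl-3-[(2R,3S,6E)-2,3,8-trihydroxy-3,7-dimethyloct-6-enyl]oct-6-enethioate (not isolated) | CCSC(=O)[C@@H](C)[C@H](CC/C(C)=C/COCc1ccc(OC)cc1)C[C@@H](O)[C@@](C)(O)CC/C=C(\C)CO | intermediate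
26 | (3S,4R,6R)-6-[(2S,5E)-2,7-dihydroxy-6-methylhept-5-en-2-yl]-4-[(3E)-5-(4-methoxybenzyloxy)-3-methylpent-3-enyl]-3-methyltetrahydropyran-2-one | C[C@@H]1C(=O)O[C@H](C[C@H]1CC/C(C)=C/COCc2ccc(OC)cc2)[C@@](C)(O)CC/C=C(\C)CO | intermediate
27 | C12 methanesulfonate of 26 (not isolated) | C[C@@H]1C(=O)O[C@H](C[C@H]1CC/C(C)=C/COCc2ccc(OC)cc2)[C@@](C)(O)CC/C=C(\C)COS(C)(=O)=O | intermediate
28 | (3S,4R,6R)-6-[(2S,5E)-2-hydroxy-6-methyl-7-(phenylsulfonyl)hept-5-en-2-yl]-4-[(3E)-5-(4-methoxybenzyloxy)-3-methylpent-3-enyl]-3-methyltetrahydropyran-2-one | C[C@@H]1C(=O)O[C@H](C[C@H]1CC/C(C)=C/COCc2ccc(OC)cc2)[C@@](C)(O)CC/C=C(\C)CS(=O)(=O)c3ccccc3 | intermediate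
29 | triethylsilyl ether of 28 at the tertiary (C17) hydroxyl | C[C@@H]1C(=O)O[C@H](C[C@H]1CC/C(C)=C/COCc2ccc(OC)cc2)[C@@](C)(O[Si](CC)(CC)CC)CC/C=C(\C)CS(=O)(=O)c3ccccc3 | intermediate
30 | C11 allylic alcohol: 29 with the 4-methoxybenzyl group replaced by hydrogen | C[C@@H]1C(=O)O[C@H](C[C@H]1CC/C(C)=C/CO)[C@@](C)(O[Si](CC)(CC)CC)CC/C=C(\C)CS(=O)(=O)c2ccccc2 | intermediate
31 | (9S,10S)-epoxy alcohol: lactone C6 side chain is 2-[(2S,3S)-3-(hydroxymethyl)-2-methyloxiran-2-yl]ethyl | C[C@@H]1C(=O)O[C@H](C[C@H]1CC[C@]2(C)O[C@H]2CO)[C@@](C)(O[Si](CC)(CC)CC)CC/C=C(\C)CS(=O)(=O)c3ccccc3 | intermediate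
32 | C11 epoxy iodide: side chain is 2-[(2S,3R)-3-(iodomethyl)-2-methyloxiran-2-yl]ethyl (same geometry as in 31) | C[C@@H]1C(=O)O[C@H](C[C@H]1CC[C@]2(C)O[C@H]2CI)[C@@](C)(O[Si](CC)(CC)CC)CC/C=C(\C)CS(=O)(=O)c3ccccc3 | intermediate
33 | macrocyclic sulfone triethylsilyl ether (2S,4R,6R,9S,10S,17S; E C13=C14; C12 sulfone as either epimer; not isolated) | C[C@@H]1C(=O)O[C@@H]2C[C@H]1CC[C@]1(C)O[C@H]1CC(S(=O)(=O)c3ccccc3)/C(C)=C/CC[C@]2(C)O[Si](CC)(CC)CC | intermediate
34 | macrocyclic sulfone with free C17 hydroxyl (2S,4R,6R,9S,10S,17S; E C13=C14; C12 sulfone as either epimer) | C[C@@H]1C(=O)O[C@@H]2C[C@H]1CC[C@]1(C)O[C@H]1CC(S(=O)(=O)c3ccccc3)/C(C)=C/CC[C@]2(C)O | intermediate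
35 | 14-membered 9,10-epoxy-17-hydroxy lactone with E C13=C14 (2S,4R,6R,9S,10S,17S) | C[C@@H]1C(=O)O[C@@H]2C[C@H]1CC[C@]1(C)O[C@H]1CC/C(C)=C/CC[C@]2(C)O | intermediate
36 | CNP0297487.4: 14-membered 9,10-epoxy-13-hydroperoxy-17-hydroxy lactone with E C14=C15 (2S,4R,6R,9S,10S,13S,17S) | C[C@@H]1C(=O)O[C@@H]2C[C@H]1CC[C@]1(C)O[C@H]1CC[C@](C)(OO)/C=C/C[C@]2(C)O | target

Total step count: 25. Longest linear sequence: 18 steps (steps 1–7, 9 and 16–25). Steps 8 and 10–15 supply the two partners.

Least certain steps and fallbacks.

Step 16 (key step). The most likely failure is slow or incomplete C-methylation of the magnesium thioester enolate: proton quench on work-up, or loss of thiolate to a ketene on warming. Facial selectivity at C6 may also erode if the dioxolane oxygens chelate the metals or if the long functionalised Grignard reagent fits the catalyst poorly. The fallback separates the two bond formations and uses established reactions. From 12 and 21 the conjugate addition is run alone and quenched with NH4Cl to give the C2-unsubstituted thioester F1. F1 is then enolised with LDA in THF/DMPU at −78 °C and methylated with iodomethane (lithium thioester enolate alkylation). The route is rejoined at 24, again as a C2 mixture that step 17 corrects.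

Step 23 (macrocyclisation). Four processes threaten the closure. The carbanion may attack the iodine atom and trigger reductive fragmentation of the epoxy iodide to an allylic alkoxide. Deprotonation at C2 may lead to a seven-membered ring by C2 alkylation. Intermolecular alkylation competes if the dilution is insufficient. A second deprotonation at C12 of 33 could open the γ,δ-epoxide to a cyclopropane. The fallback changes the electrophile and the timing of the epoxidation. From 30 the allylic bromide F2 is made (CBr4, PPh3) and cyclised with LiN(SiMe3)2 under high dilution to the macrocyclic diene sulfone F3, the classical sulfone/allylic bromide closure. A Shi epoxidation with the enantiomer of the fructose-derived ketone (L series, chosen by analogy with other E trisubstituted alkenes to give 9S,10S) should then select C9=C10, because C13=C14 is deactivated by the allylic sulfone. The route is rejoined at 33.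

Step 24 (desulfonylation). The allyl anion has two secondary termini and no intrinsic bias. Protonation at C14 instead of C12 would move the alkene to C12=C13, and the alkene geometry may scramble. The fallback fixes the position mechanistically by a double allylic transposition. From 34, Bu3SnH and AIBN in benzene at 80 °C replace the sulfonyl group by a radical SH2′ substitution and give the allylstannane F4 (tin at C14, alkene at C12=C13). Protodestannylation with acetic acid in CH2Cl2 (SE2′, proton to C12) returns the alkene to C13=C14. The route is rejoined at 35.

Step 25 (ene reaction). Hydrogen abstraction from the C13 methyl would give the C14 hydroperoxide with an exocyclic methylene, and oxygen may approach the wrong face of the ring and give the C13 epimer. The fallback builds the same group stepwise with enforced regiochemistry and a different stereochemical course (anti addition instead of a suprafacial ene process). It sets out from 33, which is isolated instead of desilylated and desulfonylated as in step 24 to the silyl ether F5; the silyl group prevents bromoetherification by the C17 hydroxyl. Bromohydroperoxidation (1,3-dibromo-5,5-dimethylhydantoin, concentrated H2O2, Et2O, −40 °C) gives the bromo hydroperoxide F6, with the hydroperoxide at the tertiary C13. Protection with 2-methoxypropene and PPTS gives the peroxyketal F7. DBU in toluene eliminates HBr toward C15, the only β-hydrogens, and gives the allylic peroxyketal F8. Bu4NF/AcOH followed by aqueous acetic acid removes both protecting groups. The route is rejoined at 36.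

Step 5 (vinyl coupling). The C5 carbon carries a β-oxygen and sits next to the fully substituted dioxolane carbon, so the displacement may be slow; attack of the Grignard reagent at sulfur (cleavage of the S–O bond back to the alcohol) or homocoupling of the vinyl reagent could then take over. The fallback uses a smaller and more nucleophilic sp carbon in a dipolar aprotic solvent and adjusts the oxidation level afterwards. From 6 the tosylate is displaced by lithium acetylide–ethylenediamine complex (LiC≡CH·H2NCH2CH2NH2) in DMSO at rt to give the terminal alkyne F9. Semi-hydrogenation (H2, Pd on CaCO3 poisoned with Pb(OAc)2, quinoline, EtOAc) reduces only the alkyne, since the trisubstituted alkene is inert to this catalyst. The route is rejoined at 7.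

## Further compounds

F1 | step 16 | C2-unsubstituted C6-alkyl thioester (6R) | CCSC(=O)C[C@H](CC/C(C)=C/COCc1ccc(OC)cc1)C[C@H]1OC(C)(C)O[C@@]1(C)CC/C=C(\C)CO[Si](C)(C)C(C)(C)C
F2 | step 23 | C11 allylic bromide of 30 | C[C@@H]1C(=O)O[C@H](C[C@H]1CC/C(C)=C/CBr)[C@@](C)(O[Si](CC)(CC)CC)CC/C=C(\C)CS(=O)(=O)c2ccccc2
F3 | step 23 | macrocyclic diene sulfone triethylsilyl ether (E C9=C10, E C13=C14) | C[C@@H]1C(=O)O[C@@H]2C[C@H]1CC/C(C)=C/CC(S(=O)(=O)c3ccccc3)/C(C)=C/CC[C@]2(C)O[Si](CC)(CC)CC
F4 | step 24 | macrocyclic C14 tributylstannane with C12=C13 alkene (geometry and C14 configuration not assigned) | C[C@@H]1C(=O)O[C@@H]2C[C@H]1CC[C@]1(C)O[C@H]1CC=C(C)C(CC[C@]2(C)O)[Sn](CCCC)(CCCC)CCCC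
F5 | step 25 | C17 triethylsilyl ether of 35 | C[C@@H]1C(=O)O[C@@H]2C[C@H]1CC[C@]1(C)O[C@H]1CC/C(C)=C/CC[C@]2(C)O[Si](CC)(CC)CC
F6 | step 25 | C13 hydroperoxide C14 bromide (anti adduct) of F5 | C[C@@H]1C(=O)O[C@@H]2C[C@H]1CC[C@]1(C)O[C@H]1CC[C@](C)(OO)[C@H](Br)CC[C@]2(C)O[Si](CC)(CC)CC
F7 | step 25 | 2-methoxyprop-2-yl peroxyketal of F6 | C[C@@H]1C(=O)O[C@@H]2C[C@H]1CC[C@]1(C)O[C@H]1CC[C@](C)(OOC(C)(C)OC)[C@H](Br)CC[C@]2(C)O[Si](CC)(CC)CC
F8 | step 25 | allylic peroxyketal with E C14=C15 and C17 silyl ether | C[C@@H]1C(=O)O[C@@H]2C[C@H]1CC[C@]1(C)O[C@H]1CC[C@](C)(OOC(C)(C)OC)/C=C/C[C@]2(C)O[Si](CC)(CC)CC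
F9 | step 5 | (4S,5R)-2,2,4-trimethyl-4-(4-methylpent-3-enyl)-5-(prop-2-ynyl)-1,3-dioxolane | C#CC[C@H]1OC(C)(C)O[C@@]1(C)CCC=C(C)C
A1 | alternative 1 | 14-membered epoxy alkenyl hydroxy lactone (identical with 35) | C[C@@H]1C(=O)O[C@@H]2C[C@H]1CC[C@]1(C)O[C@H]1CC/C(C)=C/CC[C@]2(C)O
A2 | alternative 1 | 16-membered E C2=C6 enoate macrolactone with iodomethyl group on C4 | C/C1=C\CC[C@]2(C)O[C@H]2CC/C(C)=C/CC[C@](C)(O)[C@@H](CI)OC1=O
A3 | alternative 2 | bis-epoxy diol methyl ester | COC(=O)[C@@H](C)[C@@H](C[C@@H]1O[C@@]1(C)CO)CC[C@]1(C)O[C@H]1CO
A4 | alternative 2 | bis-allylic diol methyl ester | COC(=O)[C@@H](C)[C@@H](C/C=C(\C)CO)CC/C(C)=C/CO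
A5 | alternative 2 | (R)-limonene | CC1=CC[C@@H](CC1)C(C)=C
A6 | alternative 3 | 6-substituted 4-methoxy-3-methyl-5,6-dihydropyran-2-one | CC1=C(OC)C[C@@H](OC1=O)[C@@](C)(OC(=O)c2ccccc2)CC/C=C(\C)CO[Si](C)(C)C(C)(C)C
A7 | alternative 3 | C4 aldehyde with C17 benzoate and C12 silyl ether | O=C[C@@](C)(OC(=O)c1ccccc1)CC/C=C(\C)CO[Si](C)(C)C(C)(C)C
A8 | alternative 3 | 1,3-dimethoxy-2-methyl-1-(trimethylsilyloxy)buta-1,3-diene | COC(=C)C(C)=C(OC)O[Si](C)(C)C
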